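**Plan**
- **Enabling feature:** the only ring is a benzene with the C15 chain on C1, oxygen on C3 and C5, and H on C2, C4 and C6. A 3-alkylcyclobutenone (supplying C1, C2, C3, C6) and an alkoxyethyne (C4, C5) assemble exactly this all-meta pattern, which makes the key step possible.
- **Retrosynthetic cuts, in order:** the O-acyl and O-protecting bonds, then ring bonds C2–C3, C3–C4 and C5–C6, then the ring–chain bond C1–C1′, then chain bond C7′–C8′ next to the alkene.
- **Forward order:** C7′–C8′ forms by acetylide alkylation and the alkyne is reduced to the Z-alkene. C1–C1′ forms by adding the chain organolithium to a purchased four-membered ring. The benzene ring, the only ring made, closes last, followed by deprotection, peracetylation and selective removal of the aryl acetates.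
- **Stereochemistry:** C10′ (R) is bought in (R)-oct-1-yn-3-ol and no later step breaks a bond at that carbon. The Z geometry comes from syn semihydrogenation.
- **Protecting-group logic:** the ynol ether carries a 2-(trimethylsilyl)ethyl group, so one fluoride treatment frees both C5–OH and C10′–OH. A plain alkyl ether of a resorcinol monoether resists thiolates (the ring is already a phenoxide) and would need Lewis acids that ionise the allylic C–O bond.

Key step: step 7

Assumption: 1-bromo-7-chloroheptane and 3-ethoxycyclobut-2-en-1-one are treated as purchasable building blocks; arene atoms are numbered C1 (chain), C3 (hydroxyl from the ketone), C5 (ether oxygen), and chain atoms C1′–C15′ counted from the ring.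

**Step 1**
Reactants: 1 (R)-oct-1-yn-3-ol
Product: 2 (R)-tert-butyldimethyl(oct-1-yn-3-yloxy)silane
Conditions: TBSCl, imidazole, DMF, 0 °C → rt
Reagents that add atoms: tert-butyldimethylsilyl chloride, `CC(C)(C)[Si](C)(C)Cl`
Why: Imidazole-promoted O-silylation of a secondary alcohol touches no bond at the stereocentre, so the R configuration is carried on unchanged.

**Step 2**
Reactants: 2 (R)-tert-butyldimethyl(oct-1-yn-3-yloxy)silane; 3 1-bromo-7-chloroheptane
Product: 5 (R)-10-(tert-butyldimethylsilyloxy)-1-chloropentadec-8-yne, via lithium acetylide 4 (not isolated)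
Conditions: n-BuLi, THF, −78 °C; then 3, DMPU, −78 °C → rt
Reagents that add atoms: none
Why: SN2 alkylation of a lithium acetylide in a dipolar medium forms C7′–C8′, and bromide leaves much faster than chloride, so the chloride end is kept for step 4.

**Step 3**
Reactants: 5 (R)-10-(tert-butyldimethylsilyloxy)-1-chloropentadec-8-yne
Product: 6 (R,Z)-10-(tert-butyldimethylsilyloxy)-1-chloropentadec-8-ene
Conditions: H2 (1 atm), Pd/CaCO3 poisoned with Pb(OAc)2, quinoline, hexane, rt
Reagents that add atoms: none
Why: Lindlar semihydrogenation delivers both hydrogens syn from the poisoned palladium surface and should stop at the Z-alkene, with the alkyl chloride and silyl ether inert.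

**Step 4**
Reactants: 6 (R,Z)-10-(tert-butyldimethylsilyloxy)-1-chloropentadec-8-ene
Product: 7 (R,Z)-10-(tert-butyldimethylsilyloxy)-1-iodopentadec-8-ene
Conditions: NaI, butan-2-one, reflux, exclusion of light
Reagents that add atoms: sodium iodide, `[Na+].[I-]`
Why: Finkelstein halide exchange, driven by precipitation of NaCl, should give the primary iodide needed for clean lithium–iodine exchange.

**Step 5**
Reactants: 7 (R,Z)-10-(tert-butyldimethylsilyloxy)-1-iodopentadec-8-ene; 8 3-ethoxycyclobut-2-en-1-one
Product: 11 (R,Z)-3-[10-(tert-butyldimethylsilyloxy)pentadec-8-en-1-yl]cyclobut-2-en-1-one, via alkyllithium 9 (not isolated), via lithium alkoxide adduct 10 (not isolated)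
Conditions: t-BuLi (2.1 equiv), pentane–Et2O, −78 °C; then 8, Et2O, −78 °C → −20 °C; then 0.5 M aq. HCl, 0 °C
Reagents that add atoms: water, `O`
Why: Lithium–iodine exchange, 1,2-addition of the primary alkyllithium to the vinylogous ester and acid-induced loss of ethanol with carbonyl transposition (a Stork–Danheiser-type sequence) form C1–C1′; enolisation of 8 is disfavoured because it would give an antiaromatic cyclobutadienolate, and the carbinol centre of 10 is destroyed again.

**Step 6**
Reactants: 12 2-(trimethylsilyl)ethanol; 13 trichloroethene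
Product: 17 [2-(ethynyloxy)ethyl]trimethylsilane, via potassium alkoxide 14 (not isolated), via dichlorovinyl ether 15 (not isolated), via lithium alkoxyacetylide 16 (not isolated)
Conditions: KH, THF, 0 °C; 13, −50 °C → rt; n-BuLi (2.4 equiv), −78 °C → −40 °C; H2O, −78 °C
Reagents that add atoms: none
Why: This is the standard one-pot alkoxyethyne synthesis, in which the alkoxide substitutes one chloride of trichloroethene and n-BuLi then effects dehydrochlorination and chlorine–lithium exchange before protonation; it is applied here to an alcohol whose residue later serves as a fluoride-labile phenol protecting group.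

**Step 7**
Reactants: 11 (R,Z)-3-[10-(tert-butyldimethylsilyloxy)pentadec-8-en-1-yl]cyclobut-2-en-1-one; 17 [2-(ethynyloxy)ethyl]trimethylsilane
Product: 22 (R,Z)-3-[10-(tert-butyldimethylsilyloxy)pentadec-8-en-1-yl]-5-[2-(trimethylsilyl)ethoxy]phenol, via vinylketene 18 (not isolated), via alkenylcyclobutenone 19 (not isolated), via dienylketene 20 (not isolated), via cyclohexadienone 21 (not isolated)
Conditions: 17 (2.5 equiv), toluene, sealed tube, 80 °C until 11 is consumed, then 110 °C
Reagents that add atoms: none
Why: At 80 °C cyclobutenone 11 opens reversibly by a four-electron electrocyclic reaction to vinylketene 18, which the electron-rich triple bond of 17 intercepts in a [2+2] cycloaddition that forms C3–C4 and C5–C6 and closes the transient four-membered ring of 19. A second four-electron opening of 19 cleaves the old C3–C6 bond to give dienylketene 20, whose six-electron disrotatory electrocyclisation forms C2–C3 and closes the six-membered ring as dienone 21, which tautomerises to phenol 22. This is the Danheiser benzannulation of a 3-alkylcyclobutenone with an alkoxyalkyne, the established route to 5-alkylresorcinol monoethers. The regiocontrol it needs comes from the polarity of the partners: the electrophilic ketene carbonyl carbon bonds to the unsubstituted, nucleophilic carbon of the ynol ether, so the ether oxygen ends meta to the new hydroxyl and both end meta to the chain. The chemoselectivity it needs is secured because the unactivated Z-alkene cannot compete with the ynol ether as ketenophile and because the medium is neutral, so the allylic silyl ether cannot ionise. No lasting stereocentre is created (the sp3 ring carbon of 19 becomes planar again), and holding the bath at 80 °C until 11 is consumed should keep retro-ene loss of 17 slow before the finish at 110 °C.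

**Step 8**
Reactants: 22 (R,Z)-3-[10-(tert-butyldimethylsilyloxy)pentadec-8-en-1-yl]-5-[2-(trimethylsilyl)ethoxy]phenol
Product: 23 (R,Z)-5-(10-hydroxypentadec-8-en-1-yl)benzene-1,3-diol
Conditions: TBAF (6 equiv), THF–DMPU, 60 °C, argon; aqueous work-up
Reagents that add atoms: none
Why: Fluoride-induced desilylation cleaves the Si–O bond at C10′ and fragments the 2-silylethyl aryl ether to ethene and aryloxide, a leaving group no worse than the hemiformal alkoxide expelled in SEM ether cleavage, and the basic, non-ionising medium leaves the allylic C–O bond and the Z-alkene untouched.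

**Step 9**
Reactants: 23 (R,Z)-5-(10-hydroxypentadec-8-en-1-yl)benzene-1,3-diol
Product: 24 (R,Z)-5-(10-acetoxypentadec-8-en-1-yl)-1,3-phenylene diacetate
Conditions: Ac2O, pyridine, DMAP (cat.), CH2Cl2, 0 °C → rt
Reagents that add atoms: acetic anhydride, `CC(=O)OC(C)=O`
Why: DMAP-catalysed O-acylation of all three hydroxyl groups takes place at oxygen only, so C10′ keeps its configuration.

**Step 10**
Reactants: 24 (R,Z)-5-(10-acetoxypentadec-8-en-1-yl)-1,3-phenylene diacetate
Product: 25 (R,Z)-1-(3,5-dihydroxyphenyl)pentadec-8-en-10-yl acetate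
Conditions: NH4OAc, MeOH–H2O (4:1), rt
Reagents that add atoms: none
Why: Chemoselective transesterification under near-neutral conditions should remove only the two aryl acetates, whose phenoxide leaving groups make them far more reactive than the hindered secondary allylic acetate.

**Compound list**
1 | (R)-oct-1-yn-3-ol | `CCCCC[C@H](C#C)O` | starting material
2 | (R)-tert-butyldimethyl(oct-1-yn-3-yloxy)silane | `CCCCC[C@H](C#C)O[Si](C)(C)C(C)(C)C` | intermediate
3 | 1-bromo-7-chloroheptane | `ClCCCCCCCBr` | starting material
4 | lithium acetylide of 2 | `CCCCC[C@H](C#C[Li])O[Si](C)(C)C(C)(C)C` | intermediate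
5 | (R)-10-(tert-butyldimethylsilyloxy)-1-chloropentadec-8-yne | `CCCCC[C@H](C#CCCCCCCCCl)O[Si](C)(C)C(C)(C)C` | intermediate
6 | (R,Z)-10-(tert-butyldimethylsilyloxy)-1-chloropentadec-8-ene | `CCCCC[C@H](/C=C\CCCCCCCCl)O[Si](C)(C)C(C)(C)C` | intermediate
7 | (R,Z)-10-(tert-butyldimethylsilyloxy)-1-iodopentadec-8-ene | `CCCCC[C@H](/C=C\CCCCCCCI)O[Si](C)(C)C(C)(C)C` | intermediate
8 | 3-ethoxycyclobut-2-en-1-one | `CCOC1=CC(=O)C1` | starting material
9 | (R,Z)-[10-(tert-butyldimethylsilyloxy)pentadec-8-en-1-yl]lithium | `CCCCC[C@H](/C=C\CCCCCCC[Li])O[Si](C)(C)C(C)(C)C` | intermediate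
10 | lithium 1-[(R,Z)-10-(tert-butyldimethylsilyloxy)pentadec-8-en-1-yl]-3-ethoxycyclobut-2-en-1-olate (both epimers at the carbinol carbon) | `CCCCC[C@H](/C=C\CCCCCCCC1(O[Li])C=C(OCC)C1)O[Si](C)(C)C(C)(C)C` | intermediate
11 | (R,Z)-3-[10-(tert-butyldimethylsilyloxy)pentadec-8-en-1-yl]cyclobut-2-en-1-one | `CCCCC[C@H](/C=C\CCCCCCCC1=CC(=O)C1)O[Si](C)(C)C(C)(C)C` | intermediate
12 | 2-(trimethylsilyl)ethanol | `C[Si](C)(C)CCO` | starting material
13 | trichloroethene | `ClC=C(Cl)Cl` | starting material
14 | potassium 2-(trimethylsilyl)ethoxide | `C[Si](C)(C)CC[O-].[K+]` | intermediate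
15 | (E)-[2-(1,2-dichloroethenyloxy)ethyl]trimethylsilane | `C[Si](C)(C)CCO/C(Cl)=C\Cl` | intermediate
16 | lithium 2-[2-(trimethylsilyl)ethoxy]ethynide | `C[Si](C)(C)CCOC#C[Li]` | intermediate
17 | [2-(ethynyloxy)ethyl]trimethylsilane | `C[Si](C)(C)CCOC#C` | intermediate
18 | (R,Z)-13-(tert-butyldimethylsilyloxy)-3-methylideneoctadeca-1,11-dien-1-one (vinylketene) | `CCCCC[C@H](/C=C\CCCCCCCC(=C)C=C=O)O[Si](C)(C)C(C)(C)C` | intermediate
19 | 4-[(R,Z)-12-(tert-butyldimethylsilyloxy)heptadeca-1,10-dien-2-yl]-3-[2-(trimethylsilyl)ethoxy]cyclobut-2-en-1-one (both epimers at C4) | `CCCCC[C@H](/C=C\CCCCCCCC(=C)C1C(=O)C=C1OCC[Si](C)(C)C)O[Si](C)(C)C(C)(C)C` | intermediate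
20 | (3E,13Z,15R)-15-(tert-butyldimethylsilyloxy)-5-methylidene-3-[2-(trimethylsilyl)ethoxy]icosa-1,3,13-trien-1-one (dienylketene, ketene and alkenyl arms cis) | `CCCCC[C@H](/C=C\CCCCCCCC(=C)/C=C(OCC[Si](C)(C)C)\C=C=O)O[Si](C)(C)C(C)(C)C` | intermediate
21 | (R,Z)-5-[10-(tert-butyldimethylsilyloxy)pentadec-8-en-1-yl]-3-[2-(trimethylsilyl)ethoxy]cyclohexa-2,4-dien-1-one | `CCCCC[C@H](/C=C\CCCCCCCC1=CC(OCC[Si](C)(C)C)=CC(=O)C1)O[Si](C)(C)C(C)(C)C` | intermediate
22 | (R,Z)-3-[10-(tert-butyldimethylsilyloxy)pentadec-8-en-1-yl]-5-[2-(trimethylsilyl)ethoxy]phenol | `CCCCC[C@H](/C=C\CCCCCCCc1cc(O)cc(OCC[Si](C)(C)C)c1)O[Si](C)(C)C(C)(C)C` | intermediate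
23 | (R,Z)-5-(10-hydroxypentadec-8-en-1-yl)benzene-1,3-diol | `CCCCC[C@H](/C=C\CCCCCCCc1cc(O)cc(O)c1)O` | intermediate
24 | (R,Z)-5-(10-acetoxypentadec-8-en-1-yl)-1,3-phenylene diacetate | `CCCCC[C@H](/C=C\CCCCCCCc1cc(OC(C)=O)cc(OC(C)=O)c1)OC(C)=O` | intermediate
25 | (R,Z)-1-(3,5-dihydroxyphenyl)pentadec-8-en-10-yl acetate | `CCCCC[C@H](/C=C\CCCCCCCc1cc(O)cc(O)c1)OC(C)=O` | target

**Totals**
- Total step count: 10.
- Longest linear sequence: 9 steps (steps 1–5 and 7–10, from 1). Step 6 is a one-step side branch.

**Steps most likely to fail**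

**Step 7.**
- What may go wrong: retro-ene fragmentation of the ynol ether, helped by the β-silicon, may compete with the thermal opening of the cyclobutenone. Self-reaction of the ketenes or acylation of the product phenol may also erode the conversion.
- Fallback, from 11 back to 19: the same vinylketene is made by elimination at low temperature, so the ynol ether is never heated.
- Heating 11 in wet 1,4-dioxane lets water trap the vinylketene as (R,Z)-13-(tert-butyldimethylsilyloxy)-3-methylideneoctadec-11-enoic acid F1.
- 1-Chloro-N,N,2-trimethylprop-1-en-1-amine in CH2Cl2 then converts the acid under neutral conditions into (R,Z)-13-(tert-butyldimethylsilyloxy)-3-methylideneoctadec-11-enoyl chloride F2.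
- Slow addition of Et3N to F2 and 17 at 0 °C generates 18 by dehydrochlorination, so the [2+2] step to 19 runs cold. Compound 19 alone is then heated in toluene to give 22.

**Step 6.**
- What may go wrong: Peterson-type fragmentation of the β-silyl alkoxide may occur before it is captured. The volatile, acid- and heat-sensitive product may also be lost on isolation.
- Fallback, from 12 back to 17: this route avoids any free alkoxide.
- Transfer vinylation of 12 with butyl vinyl ether (Pd(OCOCF3)2, 4,7-diphenyl-1,10-phenanthroline, Et3N) should give trimethyl[2-(vinyloxy)ethyl]silane F3.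
- Bromine in pentane at −78 °C adds to the enol ether to give [2-(1,2-dibromoethoxy)ethyl]trimethylsilane F4.
- NaNH2 in liquid NH3 removes two equivalents of HBr and leaves sodium 2-[2-(trimethylsilyl)ethoxy]ethynide F5, which water protonates to 17.

**Step 8.**
- What may go wrong: fragmentation of the aryl 2-silylethyl ether may stall, because the ring is already a phenoxide under TBAF. Long heating may bring on air oxidation of the electron-rich ring.
- Fallback, from 7 back to 23: the resorcinol is brought in ready-made with two fluoride-labile silyl ethers.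
- Zn dust and LiCl in THF insert into 7 to give (R,Z)-[10-(tert-butyldimethylsilyloxy)pentadec-8-en-1-yl]zinc iodide F6.
- Commercial 5-bromobenzene-1,3-diol is silylated (TBSCl, imidazole) to 1-bromo-3,5-bis(tert-butyldimethylsilyloxy)benzene F7.
- Negishi coupling of F6 with F7 (PdCl2(dppf), THF, 50 °C) should give (R,Z)-1,3-bis(tert-butyldimethylsilyloxy)-5-[10-(tert-butyldimethylsilyloxy)pentadec-8-en-1-yl]benzene F8.
- TBAF at room temperature strips all three silyl groups from F8 to give 23.

**Further compounds**
F1 | step 7 | (R,Z)-13-(tert-butyldimethylsilyloxy)-3-methylideneoctadec-11-enoic acid | `CCCCC[C@H](/C=C\CCCCCCCC(=C)CC(=O)O)O[Si](C)(C)C(C)(C)C`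
F2 | step 7 | (R,Z)-13-(tert-butyldimethylsilyloxy)-3-methylideneoctadec-11-enoyl chloride | `CCCCC[C@H](/C=C\CCCCCCCC(=C)CC(=O)Cl)O[Si](C)(C)C(C)(C)C`
F3 | step 6 | trimethyl[2-(vinyloxy)ethyl]silane | `C[Si](C)(C)CCOC=C`
F4 | step 6 | [2-(1,2-dibromoethoxy)ethyl]trimethylsilane (racemic) | `C[Si](C)(C)CCOC(Br)CBr`
F5 | step 6 | sodium 2-[2-(trimethylsilyl)ethoxy]ethynide | `C[Si](C)(C)CCOC#C[Na]`
F6 | step 8 | (R,Z)-[10-(tert-butyldimethylsilyloxy)pentadec-8-en-1-yl]zinc iodide | `CCCCC[C@H](/C=C\CCCCCCC[Zn]I)O[Si](C)(C)C(C)(C)C`
F7 | step 8 | 1-bromo-3,5-bis(tert-butyldimethylsilyloxy)benzene | `CC(C)(C)[Si](C)(C)Oc1cc(Br)cc(O[Si](C)(C)C(C)(C)C)c1`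
F8 | step 8 | (R,Z)-1,3-bis(tert-butyldimethylsilyloxy)-5-[10-(tert-butyldimethylsilyloxy)pentadec-8-en-1-yl]benzene | `CCCCC[C@H](/C=C\CCCCCCCc1cc(O[Si](C)(C)C(C)(C)C)cc(O[Si](C)(C)C(C)(C)C)c1)O[Si](C)(C)C(C)(C)C`
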